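**Retrosynthetic overview**
- Target ⇐ hexabenzyl ether (global hydrogenolysis) ⇐ bis-ketoxime (deoximation); the two aroyl groups are carried as oximes until the end.
- Bis-ketoxime ⇐ double aryl-for-oxygen exchange with retention at the two N,O-acetal carbons (future C2/C5) of a C2-symmetric bis(isoxazoline) acetal.
- Bis(isoxazoline) acetal ⇐ furan + two aryl nitrile oxides: two dearomatizing (3+2) cycloadditions on opposite faces fix the 2,3-cis/3,4-trans/4,5-cis pattern in one operation.
- Ring order: the oxolane ring is furan's own ring; isoxazoline ring A, then isoxazoline ring B, are fused onto it and both are later opened.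
- Absolute configuration: the cycloadduct forms as a racemate and is resolved on a chiral stationary phase, so half of the material is discarded at that point.

Assumption: compounds 1 and 8 are bought; core atoms are numbered O1, C2–C5 as in the target; the absolute configuration of 7 is confirmed by anomalous-dispersion X-ray analysis.

**Step 1**
Reactants: 1 2,4-bis(benzyloxy)benzaldehyde
Product: 2 (E)-2,4-bis(benzyloxy)benzaldehyde oxime
Conditions: NH2OH·HCl, NaOAc, EtOH/H2O, rt
Reagents that add atoms: hydroxylamine hydrochloride (Cl.NO)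
Why: Oxime condensation of an aryl aldehyde; no stereocentre is formed and the C=N geometry is lost in the next step.

**Step 2**
Reactants: 2 (E)-2,4-bis(benzyloxy)benzaldehyde oxime (2.4 equiv); 3 furan (1.0 equiv)
Product: 6 racemic anti bis(isoxazoline) cycloadduct of furan, via nitrile oxide 4 (not isolated), via mono-cycloadduct 5 (not isolated)
Conditions: PhI(OAc)2 (2.6 equiv, portionwise), CH2Cl2, 0 °C to rt
Reagents that add atoms: none
Why: The trivalent iodine reagent oxidizes the aldoxime to nitrile oxide 4, which undergoes two Huisgen 1,3-dipolar cycloadditions, first to furan (dearomatization) and then to the more reactive enol ether of 5; each is suprafacial with enol-ether regiochemistry (dipole O to the O-bearing carbon), and the second dipole adds to the convex face anti to the first ring, which sets C3/C4 trans and each acetal C–O cis to its neighbouring C=N carbon (all four core centres, relative configuration only).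

**Step 3**
Reactants: 6 racemic anti bis(isoxazoline) cycloadduct
Product: 7 (2R,3S,4S,5R)-bis(isoxazoline) cycloadduct, single enantiomer
Conditions: preparative HPLC, cellulose tris(3,5-dimethylphenylcarbamate) stationary phase, hexane/i-PrOH
Reagents that add atoms: none
Why: Resolution of enantiomers by chiral-phase chromatography; no bond is formed, and the enantiomer kept has the spatial arrangement of the target at C3/C4 (the descriptors differ from the target only through CIP priorities).

**Step 4**
Reactants: 7 (2R,3S,4S,5R)-bis(isoxazoline) cycloadduct; 8 potassium [4-(benzyloxy)phenyl]trifluoroborate (3 equiv)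
Product: 10 (2S,3S,4S,5S)-bis-ketoxime, via mono-arylated isoxazoline 9 (not isolated)
Conditions: BF3·OEt2 (4 equiv), MeCN/CH2Cl2, 0 °C to rt; then H2O
Reagents that add atoms: none
Why: Proposed new method: BF3 turns 8 into the aryldifluoroborane and ionizes each N,O-acetal C–O bond of 7 (the oximate is a far better leaving group than the ring alkoxide and the oxolane oxocarbenium is the better-stabilized cation); the aryl group is delivered to C2 and then C5 from the face still held by the tethered, boron-bound oximate, which is also the face favoured by inside attack on the five-membered oxocarbenium envelope (1,2-cis, 1,3-trans and 1,4-trans preferences reinforce one another), so each C–aryl bond takes the place of the departing oxygen and gives the 2,3-cis/3,4-trans/4,5-cis array; the closest known reaction types are the BF3-mediated coupling of organotrifluoroborates with mixed acetals bearing N–O leaving groups and the 2,3-cis-selective arylzinc substitution of 2-sulfonyl tetrahydrofurans.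

**Step 5**
Reactants: 10 (2S,3S,4S,5S)-bis-ketoxime
Product: 12 (2S,3R,4R,5S)-hexabenzyl diketone, via bis(N–H ketimine) 11 (not isolated)
Conditions: TiCl3 (aq., 6 equiv), NH4OAc buffer, THF/H2O, 0 °C to rt
Reagents that add atoms: water (O)
Why: Reductive deoximation: trivalent titanium cleaves the N–O bonds to N–H ketimines that hydrolyse at once in the buffered medium (pH about 5–6), conditions mild enough that the epimerizable C3/C4 centres and the β-alkoxy ketone units are not equilibrated; no stereocentre is formed.

**Step 6**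
Reactants: 12 (2S,3R,4R,5S)-hexabenzyl diketone
Product: 13 [(2S,3R,4R,5S)-2,5-bis(4-hydroxyphenyl)oxolane-3,4-diyl]bis[(2,4-dihydroxyphenyl)methanone] (target)
Conditions: H2 (1 atm), Pd/C (10 wt% Pd on carbon), EtOAc/MeOH, rt, stopped at full debenzylation
Reagents that add atoms: none
Why: Catalytic hydrogenolysis of six aryl benzyl ethers under neutral conditions, which is faster than cleavage of the ring benzylic C–O bonds or reduction of the 2-hydroxyaryl ketones and avoids the acid or base that would epimerize C3/C4 or open the ring; no stereocentre is touched.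

**Compound list**
1 | 2,4-bis(benzyloxy)benzaldehyde | O=Cc1ccc(OCc2ccccc2)cc1OCc1ccccc1 | starting material
2 | (E)-2,4-bis(benzyloxy)benzaldehyde oxime | O/N=C/c1ccc(OCc2ccccc2)cc1OCc1ccccc1 | intermediate
3 | furan | c1ccoc1 | starting material
4 | 2,4-bis(benzyloxy)benzonitrile oxide | [O-][N+]#Cc1ccc(OCc2ccccc2)cc1OCc1ccccc1 | intermediate
5 | 3-[2,4-bis(benzyloxy)phenyl]-3a,6a-dihydrofuro[2,3-d]isoxazole, cis-fused, racemate (one enantiomer drawn) | O2N=C(c3ccc(OCc4ccccc4)cc3OCc3ccccc3)[C@@H]1C=CO[C@@H]12 | intermediate
6 | racemic anti bis(isoxazoline) cycloadduct: oxolane core cis-fused at C2–C3 and at C4–C5 to two 3-[2,4-bis(benzyloxy)phenyl]-2-isoxazolines (ring O on C2/C5, C=N carbon on C3/C4), the two isoxazolines on opposite faces; racemate (one enantiomer drawn) | O2N=C(c4ccc(OCc5ccccc5)cc4OCc4ccccc4)[C@@H]1[C@@H](C(=NO3)c4ccc(OCc5ccccc5)cc4OCc4ccccc4)[C@@H]3O[C@@H]12 | intermediate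
7 | same bis(isoxazoline) cycloadduct, single (2R,3S,4S,5R) enantiomer | O2N=C(c4ccc(OCc5ccccc5)cc4OCc4ccccc4)[C@@H]1[C@@H](C(=NO3)c4ccc(OCc5ccccc5)cc4OCc4ccccc4)[C@@H]3O[C@@H]12 | intermediate
8 | potassium [4-(benzyloxy)phenyl]trifluoroborate | [K+].F[B-](F)(F)c1ccc(OCc2ccccc2)cc1 | starting material
9 | (2S,3S,4S,5R) mono-arylated intermediate: C2 bears 4-(benzyloxy)phenyl cis to the C3 (E)-ketoxime; C4–C5 isoxazoline intact | O/N=C(c4ccc(OCc5ccccc5)cc4OCc4ccccc4)\[C@@H]1[C@@H](C(=NO3)c4ccc(OCc5ccccc5)cc4OCc4ccccc4)[C@@H]3O[C@@H]1c1ccc(OCc2ccccc2)cc1 | intermediate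
10 | (2S,3S,4S,5S)-2,5-bis[4-(benzyloxy)phenyl]oxolane-3,4-diyl bis{[2,4-bis(benzyloxy)phenyl]methanone} (E,E)-dioxime; 2,3-cis, 3,4-trans, 4,5-cis | O/N=C(c4ccc(OCc5ccccc5)cc4OCc4ccccc4)\[C@@H]1[C@@H](\C(=N/O)c4ccc(OCc5ccccc5)cc4OCc4ccccc4)[C@@H](c4ccc(OCc5ccccc5)cc4)O[C@@H]1c1ccc(OCc2ccccc2)cc1 | intermediate
11 | corresponding bis(N–H ketimine), same configuration | N=C(c4ccc(OCc5ccccc5)cc4OCc4ccccc4)[C@@H]1[C@@H](C(=N)c4ccc(OCc5ccccc5)cc4OCc4ccccc4)[C@@H](c4ccc(OCc5ccccc5)cc4)O[C@@H]1c1ccc(OCc2ccccc2)cc1 | intermediate
12 | {(2S,3R,4R,5S)-2,5-bis[4-(benzyloxy)phenyl]oxolane-3,4-diyl}bis{[2,4-bis(benzyloxy)phenyl]methanone} | O=C(c4ccc(OCc5ccccc5)cc4OCc4ccccc4)[C@@H]1[C@@H](C(=O)c4ccc(OCc5ccccc5)cc4OCc4ccccc4)[C@@H](c4ccc(OCc5ccccc5)cc4)O[C@@H]1c1ccc(OCc2ccccc2)cc1 | intermediate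
13 | [(2S,3R,4R,5S)-2,5-bis(4-hydroxyphenyl)oxolane-3,4-diyl]bis[(2,4-dihydroxyphenyl)methanone] | O=C(c1ccc(O)cc1O)[C@@H]1[C@@H](C(=O)c2ccc(O)cc2O)[C@@H](c2ccc(O)cc2)O[C@@H]1c1ccc(O)cc1 | target

**Step count and risks**
Total step count: 6 (five bond-changing steps and one resolution). Longest linear sequence: 6 steps, from 1.

The three steps most likely to fail:

Step 4 (double arylation; new for this leaving group, and elimination toward a dihydrofuran or isoxazole could compete). The fallback sets out from 7 and returns at 10. Benzenesulfinic acid with catalytic BF3·OEt2 in CH2Cl2 at 0 °C opens both N,O-acetals to the 2,5-bis(phenylsulfonyl) bis-ketoxime F1 (anomer mixture at C2/C5). Commercial 4-(benzyloxy)phenylmagnesium bromide is transmetalated with ZnBr2 to 4-(benzyloxy)phenylzinc bromide F2. In THF at rt, F2 (excess, to allow for the two oxime OH groups) replaces both sulfonyl groups through the oxocarbenium ions (sulfone substitution by an arylzinc), with the aryl entering cis to the neighbouring substituent, to give 10.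

Step 5 (deoximation; the N–H ketimines could tautomerize to enamines and epimerize C3/C4 toward the more stable all-trans isomer). The fallback sets out from 10 and returns at 12. It is an oxidative deoximation with Dess–Martin periodinane in wet CH2Cl2 over solid NaHCO3 at rt, which releases the ketones without passing through an imine; no new compound is made (F0).

Step 2 (furan is a sluggish dipolarophile, so dimerization of 4 can outrun the first cycloaddition). The fallback sets out from 2 and 3 and returns at 6. Oxime 2 is chlorinated with N-chlorosuccinimide in DMF to the hydroximoyl chloride F3. Slow addition of Et3N to F3 in neat furan gives the mono-cycloadduct 5, which is now isolated. A second portion of F3 with Et3N, added by syringe pump in CH2Cl2, converts 5 into 6.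

**Further compounds**
F1 | step 4 | (3S,4S)-2,5-bis(phenylsulfonyl)oxolane-3,4-diyl bis{[2,4-bis(benzyloxy)phenyl]methanone} (E,E)-dioxime, anomer mixture at C2/C5 | O/N=C(c4ccc(OCc5ccccc5)cc4OCc4ccccc4)\[C@@H]1[C@@H](\C(=N/O)c4ccc(OCc5ccccc5)cc4OCc4ccccc4)C(S(=O)(=O)c4ccccc4)OC1S(=O)(=O)c1ccccc1
F2 | step 4 | 4-(benzyloxy)phenylzinc bromide | Br[Zn]c1ccc(OCc2ccccc2)cc1
F0 | step 5 | none | none
F3 | step 2 | (Z)-2,4-bis(benzyloxy)-N-hydroxybenzimidoyl chloride | O/N=C(\Cl)c1ccc(OCc2ccccc2)cc1OCc1ccccc1
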